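Colleterpenol is disconnected at the ring bond C1–C14 (polyprenyl numbering: ring = C1–C14, carbinol = C15). Ring carbon C1 is allylic to C2=C3, and the ring methine C14 carries the exocyclic tertiary carbinol C15, a vicinal C/O pair that maps onto an epoxide. In the key step a sulfur-stabilised allyl carbanion at C1 opens a cis-(14R,15S)-epoxide at C14 with inversion. This one operation closes the fourteen-membered ring, sets C14 and releases the C15 alcohol with its configuration intact. The precursor is an acyclic C30 epoxy pentaene bearing phenylsulfanyl groups at C1 and C17, assembled from farnesol, a Z-allylic alcohol/asymmetric epoxidation unit and geranyl phenyl sulfide.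

Key step: step 12

Remark on the chemistry: the target is read as (14R,15S); the sulfur-bearing carbons C17 (from step 9) and C1 (from step 12) form as epimer mixtures, which is immaterial because both C–S bonds become C–H in step 13.
Remark on the chemistry: acetaldehyde N-tert-butylimine and the trifluoroethyl phosphonate of step 5 are taken as catalogue reagents.

Step 1
Reactants: 1 (2E,6E)-farnesol
Product: 2 (2E,6E)-farnesyl tert-butyldiphenylsilyl ether
Conditions: t-BuPh2SiCl, imidazole, DMF, 0 °C → rt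
Reagents that add atoms: tert-butyl(chloro)diphenylsilane, CC(C)(C)[Si](Cl)(c1ccccc1)c1ccccc1
Why: Standard silylation of the primary allylic alcohol; the bulky silyl ether should withstand the oxidations, strong bases and hydride used before step 10.

Step 2
Reactants: 2 (2E,6E)-farnesyl tert-butyldiphenylsilyl ether
Product: 3 (2E,6E,10E)-12-(tert-butyldiphenylsilyloxy)-2,6,10-trimethyldodeca-2,6,10-trien-1-ol
Conditions: SeO2 (cat.), t-BuOOH, salicylic acid (cat.), CH2Cl2, 0 °C → rt
Reagents that add atoms: tert-butyl hydroperoxide, CC(C)(C)OO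
Why: SeO2-catalysed allylic oxidation (ene reaction, then [2,3]-sigmatropic shift) should hydroxylate the (E)-methyl of the terminal isopropylidene group, the 2,3-olefin being deactivated by the allylic silyloxy group, and so fixes the E geometry of the future C10=C11 bond.

Step 3
Reactants: 3 (2E,6E,10E)-12-(tert-butyldiphenylsilyloxy)-2,6,10-trimethyldodeca-2,6,10-trien-1-ol
Product: 4 (2E,6E,10E)-1-bromo-12-(tert-butyldiphenylsilyloxy)-2,6,10-trimethyldodeca-2,6,10-triene
Conditions: CBr4, PPh3, CH2Cl2, 0 °C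
Reagents that add atoms: tetrabromomethane, BrC(Br)(Br)Br
Why: Appel reaction; bromide displaces the oxyphosphonium at the primary carbon by SN2 without allylic transposition.

Step 4
Reactants: 4 (2E,6E,10E)-1-bromo-12-(tert-butyldiphenylsilyloxy)-2,6,10-trimethyldodeca-2,6,10-triene
Product: 6 (4E,8E,12E)-14-(tert-butyldiphenylsilyloxy)-4,8,12-trimethyltetradeca-4,8,12-trienal, via N-tert-butyl imine 5 (not isolated)
Conditions: LiN(iPr)2, CH3CH=N-t-Bu, THF, −78 → 0 °C; then 4, −78 °C → rt; then aq. AcOH/NaOAc, rt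
Reagents that add atoms: acetaldehyde N-tert-butylimine, CC=NC(C)(C)C; water, O
Why: Metalloenamine (aza-enolate) alkylation; the lithiated acetaldehyde imine should displace the primary allylic bromide at C12, and mild hydrolysis of imine 5 frees the two-carbon-extended aldehyde (C13, C14).

Step 5
Reactants: 6 (4E,8E,12E)-14-(tert-butyldiphenylsilyloxy)-4,8,12-trimethyltetradeca-4,8,12-trienal
Product: 7 methyl (2Z,6E,10E,14E)-16-(tert-butyldiphenylsilyloxy)-2,6,10,14-tetramethylhexadeca-2,6,10,14-tetraenoate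
Conditions: (CF3CH2O)2P(O)CH(CH3)CO2Me, KN(SiMe3)2, 18-crown-6, THF, −78 °C
Reagents that add atoms: methyl 2-[bis(2,2,2-trifluoroethoxy)phosphoryl]propanoate, COC(=O)C(C)P(=O)(OCC(F)(F)F)OCC(F)(F)F
Why: Still–Gennari olefination; fast, irreversible elimination from the kinetic adduct should give the (Z)-trisubstituted enoate in which C13 is cis to the ester carbon C16, the geometry the cis epoxide needs.

Step 6
Reactants: 7 methyl (2Z,6E,10E,14E)-16-(tert-butyldiphenylsilyloxy)-2,6,10,14-tetramethylhexadeca-2,6,10,14-tetraenoate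
Product: 8 (2Z,6E,10E,14E)-16-(tert-butyldiphenylsilyloxy)-2,6,10,14-tetramethylhexadeca-2,6,10,14-tetraen-1-ol
Conditions: iBu2AlH, CH2Cl2, −78 °C; aq. potassium sodium tartrate
Reagents that add atoms: none
Why: 1,2-Reduction of the conjugated ester to the allylic alcohol; olefin geometry and silyl ether should be untouched.

Step 7
Reactants: 8 (2Z,6E,10E,14E)-16-(tert-butyldiphenylsilyloxy)-2,6,10,14-tetramethylhexadeca-2,6,10,14-tetraen-1-ol
Product: 9 [(2S,3R)-3-[(3E,7E,11E)-13-(tert-butyldiphenylsilyloxy)-3,7,11-trimethyltrideca-3,7,11-trien-1-yl]-2-methyloxiran-2-yl]methanol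
Conditions: Ti(OiPr)4 (cat.), L-(+)-diethyl tartrate (cat.), t-BuOOH, 4 Å molecular sieves, CH2Cl2, −20 °C
Reagents that add atoms: tert-butyl hydroperoxide, CC(C)(C)OO
Why: Katsuki–Sharpless asymmetric epoxidation, directed by the only free allylic hydroxyl, should oxidise C14=C15 alone; L-(+)-tartrate delivers oxygen to the face that gives S at the methyl-bearing carbon and, with the Z geometry, R at C14, i.e. the cis (14R,15S) epoxide.

Step 8
Reactants: 10 geraniol
Product: 11 geranyl phenyl sulfide
Conditions: PhSSPh, PBu3, THF, 0 °C → rt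
Reagents that add atoms: diphenyl disulfide, c1ccc(cc1)SSc1ccccc1
Why: Redox condensation; thiolate displaces the oxyphosphonium formed from PhSSPh/PBu3 at the primary allylic carbon by SN2 without transposition.

Step 9
Reactants: 9 [(2S,3R)-3-[(3E,7E,11E)-13-(tert-butyldiphenylsilyloxy)-3,7,11-trimethyltrideca-3,7,11-trien-1-yl]-2-methyloxiran-2-yl]methanol; 11 geranyl phenyl sulfide
Product: 14 (2E,6E,10E,18E)-(14R,15S)-1-(tert-butyldiphenylsilyloxy)-14,15-epoxy-3,7,11,15,19,23-hexamethyl-17-(phenylsulfanyl)tetracosa-2,6,10,18,22-pentaene as C17 epimers, via epoxy triflate 12 (not isolated), via lithiated geranyl phenyl sulfide 13 (not isolated)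
Conditions: 9, Tf2O, 2,6-lutidine, CH2Cl2, −78 °C (12, used cold and crude); 11, n-BuLi, THF, −78 °C (13); then 12 added, −78 → −40 °C
Reagents that add atoms: none
Why: Alkylation of a sulfur-stabilised allyl carbanion; α-lithiated 11, whose γ-carbon is fully substituted, should displace the primary triflate faster than it attacks the trisubstituted epoxide, joining C16 to C17 and leaving the epoxide stereocentres untouched.

Step 10
Reactants: 14 (2E,6E,10E,18E)-(14R,15S)-1-(tert-butyldiphenylsilyloxy)-14,15-epoxy-3,7,11,15,19,23-hexamethyl-17-(phenylsulfanyl)tetracosa-2,6,10,18,22-pentaene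
Product: 15 (2E,6E,10E,18E)-(14R,15S)-14,15-epoxy-3,7,11,15,19,23-hexamethyl-17-(phenylsulfanyl)tetracosa-2,6,10,18,22-pentaen-1-ol
Conditions: Bu4NF, THF, 0 °C → rt
Reagents that add atoms: none
Why: Fluoride-induced Si–O cleavage; epoxide, sulfide and olefins should be inert to Bu4NF.

Step 11
Reactants: 15 (2E,6E,10E,18E)-(14R,15S)-14,15-epoxy-3,7,11,15,19,23-hexamethyl-17-(phenylsulfanyl)tetracosa-2,6,10,18,22-pentaen-1-ol
Product: 16 (2E,6E,10E,18E)-(14R,15S)-14,15-epoxy-3,7,11,15,19,23-hexamethyl-1,17-bis(phenylsulfanyl)tetracosa-2,6,10,18,22-pentaene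
Conditions: PhSSPh, PBu3, THF, 0 °C → rt
Reagents that add atoms: diphenyl disulfide, c1ccc(cc1)SSc1ccccc1
Why: The redox condensation of step 8 installs the second allyl phenyl sulfide at the primary allylic C1 under neutral conditions that the epoxide should tolerate.

Step 12
Reactants: 16 (2E,6E,10E,18E)-(14R,15S)-14,15-epoxy-3,7,11,15,19,23-hexamethyl-1,17-bis(phenylsulfanyl)tetracosa-2,6,10,18,22-pentaene
Product: 18 (2S,5E)-6,10-dimethyl-4-(phenylsulfanyl)-2-[(3E,7E,11E)-4,8,12-trimethyl-2-(phenylsulfanyl)cyclotetradeca-3,7,11-trien-1-yl]undeca-5,9-dien-2-ol with the ring methine arranged as in the target, via C1-lithiated bis-sulfide 17 (not isolated)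
Conditions: n-BuLi, DABCO, THF, −78 → −20 °C, high dilution (about 0.005 M); aqueous work-up
Reagents that add atoms: none
Why: n-BuLi/DABCO removes a proton from the primary allylic sulfide carbon C1, and the α-thio allyllithium 17 attacks the secondary epoxide carbon C14 from the side opposite its C–O bond (SN2), the oxygen staying on C15 as the tertiary alkoxide. The closest known reaction type is the carbanion–epoxide macrocyclisation of ω-epoxy polyprenyl phenyl sulfides used to build fourteen-membered cembrane rings. The ring C1–C14 closes in the 14-exo-tet mode, the breaking C14–O bond lying outside the new ring. C14 is set by stereospecific inversion of the (14R) epoxide carbon and C15 keeps the configuration from step 7, so the cis epoxide translates into the (14R,15S) pair of the target (descriptors for the sulfur-free skeleton). The step needs metalation at C1 rather than C17 (primary against hindered tertiary C–H), α- rather than γ-attack of the allyl anion (the γ-carbon C3 is fully substituted and would give a twelve-membered ring with a quaternary centre), attack at the secondary rather than the fully substituted epoxide carbon, and ring closure rather than oligomerisation, which high dilution should secure.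

Step 13
Reactants: 18 (2S,5E)-6,10-dimethyl-4-(phenylsulfanyl)-2-[(3E,7E,11E)-4,8,12-trimethyl-2-(phenylsulfanyl)cyclotetradeca-3,7,11-trien-1-yl]undeca-5,9-dien-2-ol
Product: 19 colleterpenol
Conditions: Li, EtNH2, THF, −78 °C; then H2O
Reagents that add atoms: none
Why: Dissolving-metal reduction cleaves both allylic C–S bonds to allyl anions that should be protonated at the less substituted α-carbons (C1 and C17), keeping C2=C3 and C18=C19 trisubstituted and E; the non-allylic tertiary alkoxide and both stereocentres are not involved.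

Compound list
1 | (2E,6E)-farnesol, (2E,6E)-3,7,11-trimethyldodeca-2,6,10-trien-1-ol | CC(C)=CCC/C(C)=C/CC/C(C)=C/CO | starting material
2 | (2E,6E)-farnesyl tert-butyldiphenylsilyl ether | CC(C)=CCC/C(C)=C/CC/C(C)=C/CO[Si](c1ccccc1)(c2ccccc2)C(C)(C)C | intermediate
3 | (2E,6E,10E)-12-(tert-butyldiphenylsilyloxy)-2,6,10-trimethyldodeca-2,6,10-trien-1-ol | OC/C(C)=C/CC/C(C)=C/CC/C(C)=C/CO[Si](c1ccccc1)(c2ccccc2)C(C)(C)C | intermediate
4 | (2E,6E,10E)-1-bromo-12-(tert-butyldiphenylsilyloxy)-2,6,10-trimethyldodeca-2,6,10-triene | BrC/C(C)=C/CC/C(C)=C/CC/C(C)=C/CO[Si](c1ccccc1)(c2ccccc2)C(C)(C)C | intermediate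
5 | N-tert-butyl imine of aldehyde 6 | CC(C)(C)N=CCC/C(C)=C/CC/C(C)=C/CC/C(C)=C/CO[Si](c1ccccc1)(c2ccccc2)C(C)(C)C | intermediate (not isolated)
6 | (4E,8E,12E)-14-(tert-butyldiphenylsilyloxy)-4,8,12-trimethyltetradeca-4,8,12-trienal | O=CCC/C(C)=C/CC/C(C)=C/CC/C(C)=C/CO[Si](c1ccccc1)(c2ccccc2)C(C)(C)C | intermediate
7 | methyl (2Z,6E,10E,14E)-16-(tert-butyldiphenylsilyloxy)-2,6,10,14-tetramethylhexadeca-2,6,10,14-tetraenoate | COC(=O)/C(C)=C\CC/C(C)=C/CC/C(C)=C/CC/C(C)=C/CO[Si](c1ccccc1)(c2ccccc2)C(C)(C)C | intermediate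
8 | (2Z,6E,10E,14E)-16-(tert-butyldiphenylsilyloxy)-2,6,10,14-tetramethylhexadeca-2,6,10,14-tetraen-1-ol | OC/C(C)=C\CC/C(C)=C/CC/C(C)=C/CC/C(C)=C/CO[Si](c1ccccc1)(c2ccccc2)C(C)(C)C | intermediate
9 | [(2S,3R)-3-[(3E,7E,11E)-13-(tert-butyldiphenylsilyloxy)-3,7,11-trimethyltrideca-3,7,11-trien-1-yl]-2-methyloxiran-2-yl]methanol, cis epoxide, (14R,15S) in polyprenyl numbering | OC[C@]1(C)O[C@@H]1CC/C(C)=C/CC/C(C)=C/CC/C(C)=C/CO[Si](c2ccccc2)(c3ccccc3)C(C)(C)C | intermediate
10 | geraniol, (2E)-3,7-dimethylocta-2,6-dien-1-ol | CC(C)=CCC/C(C)=C/CO | starting material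
11 | geranyl phenyl sulfide, [(2E)-3,7-dimethylocta-2,6-dienyl]sulfanylbenzene | CC(C)=CCC/C(C)=C/CSc1ccccc1 | intermediate
12 | trifluoromethanesulfonate of epoxy alcohol 9 | FC(F)(F)S(=O)(=O)OC[C@]1(C)O[C@@H]1CC/C(C)=C/CC/C(C)=C/CC/C(C)=C/CO[Si](c2ccccc2)(c3ccccc3)C(C)(C)C | intermediate (not isolated)
13 | α-lithiated geranyl phenyl sulfide | [Li]C(Sc1ccccc1)/C=C(\C)CCC=C(C)C | intermediate (not isolated)
14 | (2E,6E,10E,18E)-(14R,15S)-1-(tert-butyldiphenylsilyloxy)-14,15-epoxy-3,7,11,15,19,23-hexamethyl-17-(phenylsulfanyl)tetracosa-2,6,10,18,22-pentaene, C17 epimers | CC(C)=CCC/C(C)=C/C(Sc2ccccc2)C[C@]1(C)O[C@@H]1CC/C(C)=C/CC/C(C)=C/CC/C(C)=C/CO[Si](c3ccccc3)(c4ccccc4)C(C)(C)C | intermediate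
15 | (2E,6E,10E,18E)-(14R,15S)-14,15-epoxy-3,7,11,15,19,23-hexamethyl-17-(phenylsulfanyl)tetracosa-2,6,10,18,22-pentaen-1-ol, C17 epimers | CC(C)=CCC/C(C)=C/C(Sc2ccccc2)C[C@]1(C)O[C@@H]1CC/C(C)=C/CC/C(C)=C/CC/C(C)=C/CO | intermediate
16 | (2E,6E,10E,18E)-(14R,15S)-14,15-epoxy-3,7,11,15,19,23-hexamethyl-1,17-bis(phenylsulfanyl)tetracosa-2,6,10,18,22-pentaene, C17 epimers | CC(C)=CCC/C(C)=C/C(Sc2ccccc2)C[C@]1(C)O[C@@H]1CC/C(C)=C/CC/C(C)=C/CC/C(C)=C/CSc3ccccc3 | intermediate
17 | 1-lithio derivative of 16 | CC(C)=CCC/C(C)=C/C(Sc2ccccc2)C[C@]1(C)O[C@@H]1CC/C(C)=C/CC/C(C)=C/CC/C(C)=C/C([Li])Sc3ccccc3 | intermediate (not isolated)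
18 | (2S,5E)-6,10-dimethyl-4-(phenylsulfanyl)-2-[(3E,7E,11E)-4,8,12-trimethyl-2-(phenylsulfanyl)cyclotetradeca-3,7,11-trien-1-yl]undeca-5,9-dien-2-ol; ring C1 arranged as in the target (descriptor 1S only because sulfur raises the priority of ring C2); epimers at both sulfur-bearing carbons | CC(C)=CCC/C(C)=C/C(Sc2ccccc2)C[C@](C)(O)[C@H]1C(Sc3ccccc3)/C=C(\C)CC/C=C(\C)CC/C=C(\C)CC1 | intermediate
19 | colleterpenol, (2S,5E)-6,10-dimethyl-2-[(1R,3E,7E,11E)-4,8,12-trimethylcyclotetradeca-3,7,11-trien-1-yl]undeca-5,9-dien-2-ol | CC(C)=CCC/C(C)=C/CC[C@](C)(O)[C@H]1C/C=C(\C)CC/C=C(\C)CC/C=C(\C)CC1 | target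

Total step count: 13. Longest linear sequence: 12 (steps 1–7 and 9–13; step 8 makes the side-chain fragment).

Steps most likely to fail

Step 12 (macrocyclisation). What may go wrong: intermolecular alkylation outrunning ring closure, proton transfer to the hindered sulfide carbon C17 followed by small-ring closure onto the nearby epoxide, or base-induced isomerisation of the epoxide to an allylic alcohol. The fallback sets out from 15 and comes back at 19. It makes the carbanion from an allyl sulfone, so that metalation is unambiguous and reversible and the ring closure can be run warmer. Appel bromination of 15 (CBr4, PPh3, CH2Cl2) would give the allylic bromide F1. PhSO2Na in DMF would then give the C1 phenyl sulfone F2. LiN(SiMe3)2 in THF/HMPA at high dilution should close the ring by sulfonyl carbanion–epoxide opening to the macrocyclic hydroxy sulfone F3. Li/EtNH2 would finally remove the sulfonyl and the phenylsulfanyl group together to give 19.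

Step 9 (fragment union). What may go wrong: slow SN2 displacement at a triflate-bearing carbon flanked by a fully substituted epoxide carbon, so that decomposition of the triflate, attack of the carbanion on the epoxide or γ-alkylation takes over. The fallback sets out from 9 and comes back at 18. It closes the ring first and then attaches the side chain by opening a terminal epoxide at its CH2 end.
- 3,4-Dihydro-2H-pyran with pyridinium p-toluenesulfonate would convert 9 into the tetrahydropyranyl ether F4.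
- Bu4NF would free the C1 alcohol F5, and PhSSPh/PBu3 would give the C1 phenyl sulfide F6.
- n-BuLi/DABCO at high dilution should perform the same carbanion–epoxide ring closure on this single-sulfide substrate, giving the macrocyclic tetrahydropyranyl ether F7.
- Pyridinium p-toluenesulfonate in MeOH would release the macrocyclic 1,2-diol F8.
- TsCl/pyridine should sulfonylate only the primary hydroxyl to give the monotosylate F9, and K2CO3 in MeOH would close the macrocyclic terminal epoxide F10 with C15 unchanged.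
- An excess of 13 in THF (−78 → 0 °C) should open F10 at C16 to give 18.

Step 13 (reductive removal of sulfur). What may go wrong: allylic transposition or E/Z scrambling of C2=C3 and C18=C19 when the two allyl anions are protonated, and over-reduction. The fallback sets out from 18 and comes back at 19. It replaces the dissolving metal by hydride delivery through π-allylpalladium intermediates. (NH4)6Mo7O24 (cat.)/H2O2 in EtOH should oxidise both sulfides chemoselectively to the bis-sulfone F11. PdCl2(Ph2PCH2CH2CH2PPh2) (cat.) with LiEt3BH in THF at 0 °C should then replace both allylic sulfonyl groups by hydrogen at the less substituted allyl termini, giving 19.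

Further compounds
F1 | step 12 | allylic bromide from 15, (14R,15S)-1-bromo-14,15-epoxy-17-(phenylsulfanyl) pentaene | CC(C)=CCC/C(C)=C/C(Sc2ccccc2)C[C@]1(C)O[C@@H]1CC/C(C)=C/CC/C(C)=C/CC/C(C)=C/CBr
F2 | step 12 | C1 phenyl sulfone, (14R,15S)-14,15-epoxy-1-(phenylsulfonyl)-17-(phenylsulfanyl) pentaene | CC(C)=CCC/C(C)=C/C(Sc2ccccc2)C[C@]1(C)O[C@@H]1CC/C(C)=C/CC/C(C)=C/CC/C(C)=C/CS(=O)(=O)c3ccccc3
F3 | step 12 | macrocyclic hydroxy sulfone, analogue of 18 with phenylsulfonyl on the ring | CC(C)=CCC/C(C)=C/C(Sc2ccccc2)C[C@](C)(O)[C@H]1C(S(=O)(=O)c3ccccc3)/C=C(\C)CC/C=C(\C)CC/C=C(\C)CC1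
F4 | step 9 | tetrahydropyranyl ether of 9 | O1CCCCC1OC[C@]2(C)O[C@@H]2CC/C(C)=C/CC/C(C)=C/CC/C(C)=C/CO[Si](c3ccccc3)(c4ccccc4)C(C)(C)C
F5 | step 9 | C1 alcohol from F4 | O1CCCCC1OC[C@]2(C)O[C@@H]2CC/C(C)=C/CC/C(C)=C/CC/C(C)=C/CO
F6 | step 9 | C1 phenyl sulfide from F5 | O1CCCCC1OC[C@]2(C)O[C@@H]2CC/C(C)=C/CC/C(C)=C/CC/C(C)=C/CSc3ccccc3
F7 | step 9 | macrocyclic tetrahydropyranyl ether | O1CCCCC1OC[C@](C)(O)[C@H]2C(Sc3ccccc3)/C=C(\C)CC/C=C(\C)CC/C=C(\C)CC2
F8 | step 9 | macrocyclic 1,2-diol | OC[C@](C)(O)[C@H]1C(Sc2ccccc2)/C=C(\C)CC/C=C(\C)CC/C=C(\C)CC1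
F9 | step 9 | primary monotosylate of F8 | Cc1ccc(cc1)S(=O)(=O)OC[C@](C)(O)[C@H]2C(Sc3ccccc3)/C=C(\C)CC/C=C(\C)CC/C=C(\C)CC2
F10 | step 9 | macrocyclic terminal epoxide | C1O[C@]1(C)[C@H]2C(Sc3ccccc3)/C=C(\C)CC/C=C(\C)CC/C=C(\C)CC2
F11 | step 13 | bis(phenyl sulfone) corresponding to 18 | CC(C)=CCC/C(C)=C/C(S(=O)(=O)c2ccccc2)C[C@](C)(O)[C@H]1C(S(=O)(=O)c3ccccc3)/C=C(\C)CC/C=C(\C)CC/C=C(\C)CC1
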